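## Retrosynthetic overview

1. The chromene C3=C4 bond is made last by loss of methanol from a 4-methoxychroman; the pyran ring (C4–C3 and O1–C2 bonds, C2 stereocentre) comes from a new catalytic asymmetric [4+2] annulation of a salicylaldehyde-acetal-derived ortho-quinone methide with the methallyl group of a bicyclic enone.
2. The bicyclic enone comes from Stille methallylation at C6 of the vinylogous acyl triflate of a 5-alkylated trans-hydrindane-4,6-dione; the C5 side chain is installed by reductive alkylation and double Grignard addition.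
3. The dione comes from Dieckmann closure of a trans-1,2-dimethylcyclopentane carrying an ester (future C3a) and an acetonyl group (future C7a).
4. C7a is set by a Claisen rearrangement with chirality transfer from a CBS-set carbinol; C3a is set by auxiliary-controlled alkylation of methyl 2-methylacetoacetate; the cyclopentenone is closed by alkyne hydration and aldol condensation.
5. Ring order: cyclopentene, then cyclohexanedione (hydrindane), then pyran.

Assumption: the toluene/HMPA protocol of the valine-enamine alkylation (step 2) is taken to give the (S)-product; if the sense is opposite, the THF protocol (or the D-valine auxiliary) is used, with no other change. In step 14, the catalyst enantiomer that furnishes the (2R)-chroman is the one used.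

## Route

Step 1
Reactants: 1 methyl 2-methyl-3-oxobutanoate
Product: 2 tert-butyl (2S)-2-{[(2Z)-4-methoxy-3-methyl-4-oxobut-2-en-2-yl]amino}-3-methylbutanoate
Conditions: L-valine tert-butyl ester (1.05 equiv), BF3·OEt2 (cat.), benzene, reflux, Dean–Stark
Reagents that add atoms: L-valine tert-butyl ester, CC(C)[C@H](N)C(=O)OC(C)(C)C
Why: Condensation of the ketone with the primary amine gives the hydrogen-bonded (Z)-enamino ester (enamine formation, attachment of the Koga auxiliary); no new stereocentre is formed.

Step 2
Reactants: 2 tert-butyl (2S)-2-{[(2Z)-4-methoxy-3-methyl-4-oxobut-2-en-2-yl]amino}-3-methylbutanoate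
Product: 4 methyl (2S)-2-acetyl-2-methylpent-4-ynoate, via alkylated ketimine 3 (not isolated)
Conditions: LiN(i-Pr)2 (1.2 equiv), toluene, HMPA (1 equiv), −78 °C; propargyl bromide, −78 to −40 °C; then 1 M HCl, 25 °C
Reagents that add atoms: propargyl bromide, C#CCBr; water, O
Why: The chelated lithio-enamine has one face blocked by the valine isopropyl and tert-butyl ester groups, so the halide alkylates the α-carbon from the open face and sets the (S)-quaternary centre (Koga asymmetric alkylation of α-alkyl β-keto ester enamines), and mild acid hydrolysis frees the ketone and the auxiliary.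

Step 3
Reactants: 4 methyl (2S)-2-acetyl-2-methylpent-4-ynoate
Product: 6 methyl (1S)-1,2-dimethyl-4-oxocyclopent-2-ene-1-carboxylate, via 1,4-diketone 5 (not isolated)
Conditions: Ph3PAuNTf2 (2 mol %), MeOH–H2O 10:1, 50 °C; then pyrrolidine (0.3 equiv), AcOH (0.3 equiv), 60 °C
Reagents that add atoms: water, O
Why: Carbonyl-assisted Markovnikov hydration of the terminal alkyne by the monovalent gold catalyst gives the methyl ketone, whose pyrrolidine enamine (formed at the unhindered ketone) attacks the acetyl carbonyl in an intramolecular aldol condensation; the quaternary centre has no α-hydrogen and is untouched.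

Step 4
Reactants: 6 methyl (1S)-1,2-dimethyl-4-oxocyclopent-2-ene-1-carboxylate
Product: 7 methyl (1S,4S)-4-hydroxy-1,2-dimethylcyclopent-2-ene-1-carboxylate
Conditions: (R)-2-methyl-CBS-oxazaborolidine (20 mol %), catecholborane (1.5 equiv), toluene, −78 °C; MeOH, then aq. NaOH; chromatography
Reagents that add atoms: none
Why: Corey–Bakshi–Shibata reduction delivers hydride under catalyst control with the alkenyl arm as the large group, giving the (4S)-carbinol with the hydroxyl cis to the C1 methyl; the minor enantiomer of 6 ends up mainly as the trans diastereomer and is removed on silica, which raises the ee.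

Step 5
Reactants: 7 methyl (1S,4S)-4-hydroxy-1,2-dimethylcyclopent-2-ene-1-carboxylate
Product: 9 methyl (1S,2S)-1,2-dimethyl-2-(2-oxopropyl)cyclopent-3-ene-1-carboxylate, via allyl isopropenyl ether 8 (not isolated)
Conditions: 2-methoxypropene (10 equiv), EtCO2H (5 mol %), o-xylene, sealed tube, 25 °C then 145 °C
Reagents that add atoms: 2-methoxypropene, COC(C)=C
Why: Acid-catalysed exchange gives the allyl isopropenyl ether, which undergoes a suprafacial [3,3] shift (Saucy–Marbet ketone Claisen rearrangement) that forms the new C–C bond on the face that carried the oxygen, cis to the C1 methyl, so the second quaternary centre is set with the two ring methyls trans.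

Step 6
Reactants: 9 methyl (1S,2S)-1,2-dimethyl-2-(2-oxopropyl)cyclopent-3-ene-1-carboxylate
Product: 10 methyl (1S,2R)-1,2-dimethyl-2-(2-oxopropyl)cyclopentane-1-carboxylate
Conditions: H2 (1 atm), Pd/C (10 wt %), EtOAc, 25 °C
Reagents that add atoms: none
Why: Heterogeneous hydrogenation of the cis-disubstituted ring alkene creates no stereocentre and leaves ketone and ester untouched (the descriptor at C2 changes only through CIP priorities).

Step 7
Reactants: 10 methyl (1S,2R)-1,2-dimethyl-2-(2-oxopropyl)cyclopentane-1-carboxylate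
Product: 11 (3aS,7aR)-3a,7a-dimethylhexahydro-1H-indene-4,6(2H,5H)-dione
Conditions: KOtBu (2.5 equiv), THF, 0 to 60 °C; then 1 M HCl
Reagents that add atoms: none
Why: Dieckmann-type intramolecular Claisen condensation, in which only the methyl-ketone enolate can reach the ester through a six-membered transition state and deprotonation of the β-diketone drives closure of the trans-fused ring; both stereocentres are quaternary and cannot epimerise.

Step 8
Reactants: 11 (3aS,7aR)-3a,7a-dimethylhexahydro-1H-indene-4,6(2H,5H)-dione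
Product: 13 methyl 2-[(3aS,7aR)-3a,7a-dimethyl-4,6-dioxooctahydro-1H-inden-5-yl]acetate, via alkylidene dione 12 (not isolated)
Conditions: methyl glyoxylate (1.3 equiv), Hantzsch ester (1.2 equiv), L-proline (10 mol %), CH2Cl2, 25 °C
Reagents that add atoms: methyl glyoxylate, COC(=O)C=O
Why: Three-component reductive alkylation (Knoevenagel condensation at C5, then transfer hydrogenation of the alkylidene dione by the Hantzsch ester) gives C-alkylation only; C5 stays enolised and is not a defined stereocentre.

Step 9
Reactants: 13 methyl 2-[(3aS,7aR)-3a,7a-dimethyl-4,6-dioxooctahydro-1H-inden-5-yl]acetate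
Product: 14 (3aS,7aR)-5-(2-hydroxy-2-methylpropyl)-3a,7a-dimethylhexahydro-1H-indene-4,6(2H,5H)-dione
Conditions: MeMgBr (5 equiv), THF, −20 to 25 °C; then sat. aq. NH4Cl (pH about 6), used at once
Reagents that add atoms: methylmagnesium bromide, C[Mg]Br
Why: The first equivalent converts the acidic dione into its unreactive magnesium enolate, so the double Grignard addition takes place only at the ester and gives the tertiary alcohol.

Step 10
Reactants: 14 (3aS,7aR)-5-(2-hydroxy-2-methylpropyl)-3a,7a-dimethylhexahydro-1H-indene-4,6(2H,5H)-dione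
Product: 15 (3aS,7aR)-5-(2-hydroxy-2-methylpropyl)-3a,7a-dimethyl-4-oxo-2,3,3a,4,7,7a-hexahydro-1H-inden-6-yl trifluoromethanesulfonate
Conditions: PhNTf2 (1.1 equiv), Et3N (1.5 equiv), CH2Cl2, 0 °C
Reagents that add atoms: N-phenylbis(trifluoromethanesulfonimide), O=S(=O)(N(c1ccccc1)S(=O)(=O)C(F)(F)F)C(F)(F)F
Why: O-sulfonylation of the dione enolate occurs at the less hindered oxygen (on C6, next to CH2) and not at the one next to quaternary C3a, giving the vinylogous acyl triflate with the ketone at C4 (regioselective enol triflate formation); the tertiary hydroxyl is not acidic enough to react.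

Step 11
Reactants: 15 (3aS,7aR)-5-(2-hydroxy-2-methylpropyl)-3a,7a-dimethyl-4-oxo-2,3,3a,4,7,7a-hexahydro-1H-inden-6-yl trifluoromethanesulfonate
Product: 16 (3aS,7aR)-5-(2-hydroxy-2-methylpropyl)-3a,7a-dimethyl-6-(2-methylprop-2-en-1-yl)-1,2,3,3a,7,7a-hexahydro-4H-inden-4-one
Conditions: tributyl(2-methylallyl)stannane (1.4 equiv), Pd2(dba)3 (2.5 mol %), AsPh3 (20 mol %), LiCl (3 equiv), NMP, 25 to 40 °C
Reagents that add atoms: tributyl(2-methylallyl)stannane, CCCC[Sn](CCCC)(CCCC)CC(C)=C
Why: Stille cross-coupling (oxidative addition of zerovalent palladium to the vinyl triflate, transmetalation, reductive elimination) forms the C6–CH2 bond under neutral conditions that do not move the skipped alkene into conjugation; the 2-methylallyl group has two equivalent termini, so there is no regiochemical issue.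

Step 12
Reactants: 17 4-methoxy-2-methylphenol
Product: 18 2-hydroxy-5-methoxy-3-methylbenzaldehyde
Conditions: MgCl2 (2 equiv), Et3N (4 equiv), (CH2O)n (6 equiv), MeCN, reflux; then 1 M HCl
Reagents that add atoms: paraformaldehyde (formaldehyde), C=O
Why: Magnesium-phenoxide-directed ortho-formylation (Casnati–Skattebøl reaction) takes place at the only free ortho position.

Step 13
Reactants: 18 2-hydroxy-5-methoxy-3-methylbenzaldehyde
Product: 19 2-(dimethoxymethyl)-4-methoxy-6-methylphenol
Conditions: HC(OMe)3 (5 equiv), MeOH, Amberlyst-15 (cat.), 25 °C; filtered through basic alumina, used crude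
Reagents that add atoms: trimethyl orthoformate, COC(OC)OC
Why: Acid-catalysed acetalisation with the orthoformate as methoxy donor and water scavenger gives the dry ortho-quinone methide precursor.

Step 14
Reactants: 16 (3aS,7aR)-5-(2-hydroxy-2-methylpropyl)-3a,7a-dimethyl-6-(2-methylprop-2-en-1-yl)-1,2,3,3a,7,7a-hexahydro-4H-inden-4-one, 19 2-(dimethoxymethyl)-4-methoxy-6-methylphenol (2 equiv)
Product: 20 (3aS,7aR)-5-(2-hydroxy-2-methylpropyl)-6-{[(2R)-4,6-dimethoxy-2,8-dimethyl-3,4-dihydro-2H-chromen-2-yl]methyl}-3a,7a-dimethyl-1,2,3,3a,7,7a-hexahydro-4H-inden-4-one (C4 of the chroman as an epimer mixture, both carried on)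
Conditions: the appropriate enantiomer of the IDPi chiral Brønsted acid (imidodiphosphorimidate from 3,3′-bis[3,5-bis(trifluoromethyl)phenyl]-BINOL, N-triflyl core; 5 mol %), 5 Å molecular sieves, CHCl3–cyclohexane, −40 °C; Et3N quench
Reagents that add atoms: none
Why: Proposed new method: a catalytic asymmetric intermolecular [4+2] annulation of an in situ ortho-quinone methide with an unactivated 1,1-dialkyl olefin, in which the confined chiral acid ionises acetal 19 to the O-methyl oxocarbenium/ortho-quinone methide held as a contact ion pair, the methallyl CH2 terminus of 16 attacks the benzylic carbon (Markovnikov, C4–C3 bond), and the developing tertiary cation at C2 is captured by the phenol oxygen inside the chiral pocket (O1–C2 bond) through a chair-like asynchronous transition state with the bulky CH2-bicycle pseudo-equatorial, so that catalyst control of the oxocarbenium face is relayed to C2 (2R); the closest known reactions are chiral-Brønsted-acid-catalysed intramolecular [4+2] cycloadditions of salicylaldehyde-derived ortho-quinone methides with tethered olefins, intermolecular ortho-quinone methide cycloadditions with styrenes and enol ethers, and the achiral Lewis-acid chroman synthesis from salicylaldehydes, orthoformate and 1,1-disubstituted olefins.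

Step 15
Reactants: 20 (3aS,7aR)-5-(2-hydroxy-2-methylpropyl)-6-{[(2R)-4,6-dimethoxy-2,8-dimethyl-3,4-dihydro-2H-chromen-2-yl]methyl}-3a,7a-dimethyl-1,2,3,3a,7,7a-hexahydro-4H-inden-4-one
Product: 21 (3aS,7aR)-5-(2-hydroxy-2-methylpropyl)-6-{[(2R)-6-methoxy-2,8-dimethyl-2H-chromen-2-yl]methyl}-3a,7a-dimethyl-1,2,3,3a,7,7a-hexahydro-4H-inden-4-one (CNP0295366.2)
Conditions: PPTS (20 mol %), toluene, 70 °C
Reagents that add atoms: none
Why: Mild acid-catalysed E1 loss of methanol through the ortho-oxygen-stabilised benzylic cation at C4 gives the 2H-chromene from either C4 epimer; C2 is not involved and keeps its configuration, and the acid is too weak to ionise the tertiary alcohol or the chromene C2–O bond.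

## Compound list

1 | methyl 2-methyl-3-oxobutanoate | COC(=O)C(C)C(C)=O | starting material
2 | tert-butyl (2S)-2-{[(2Z)-4-methoxy-3-methyl-4-oxobut-2-en-2-yl]amino}-3-methylbutanoate | COC(=O)/C(C)=C(/C)N[C@@H](C(C)C)C(=O)OC(C)(C)C | intermediate
3 | tert-butyl (2S)-2-{[(3S)-3-(methoxycarbonyl)-3-methylhex-5-yn-2-ylidene]amino}-3-methylbutanoate (alkylated ketimine, not isolated) | COC(=O)[C@@](C(C)=N[C@@H](C(C)C)C(=O)OC(C)(C)C)(C)CC#C | intermediate
4 | methyl (2S)-2-acetyl-2-methylpent-4-ynoate | COC(=O)[C@@](C(C)=O)(C)CC#C | intermediate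
5 | methyl (2S)-2-acetyl-2-methyl-4-oxopentanoate (1,4-diketone, not isolated) | COC(=O)[C@@](C(C)=O)(C)CC(C)=O | intermediate
6 | methyl (1S)-1,2-dimethyl-4-oxocyclopent-2-ene-1-carboxylate | COC(=O)[C@@]1(C)CC(=O)C=C1C | intermediate
7 | methyl (1S,4S)-4-hydroxy-1,2-dimethylcyclopent-2-ene-1-carboxylate (OH cis to the C1 methyl) | COC(=O)[C@@]1(C)C[C@H](O)C=C1C | intermediate
8 | methyl (1S,4S)-1,2-dimethyl-4-(prop-1-en-2-yloxy)cyclopent-2-ene-1-carboxylate (allyl isopropenyl ether, not isolated) | COC(=O)[C@@]1(C)C[C@H](OC(C)=C)C=C1C | intermediate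
9 | methyl (1S,2S)-1,2-dimethyl-2-(2-oxopropyl)cyclopent-3-ene-1-carboxylate (ring methyls trans) | COC(=O)[C@@]1(C)CC=C[C@]1(C)CC(C)=O | intermediate
10 | methyl (1S,2R)-1,2-dimethyl-2-(2-oxopropyl)cyclopentane-1-carboxylate | COC(=O)[C@@]1(C)CCC[C@]1(C)CC(C)=O | intermediate
11 | (3aS,7aR)-3a,7a-dimethylhexahydro-1H-indene-4,6(2H,5H)-dione (trans-fused) | O=C1CC(=O)[C@@]2(C)CCC[C@]2(C)C1 | intermediate
12 | methyl 2-[(3aS,7aR)-3a,7a-dimethyl-4,6-dioxooctahydro-5H-inden-5-ylidene]acetate (alkylidene dione, E/Z mixture, not isolated) | O=C1C(=CC(=O)OC)C(=O)[C@@]2(C)CCC[C@]2(C)C1 | intermediate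
13 | methyl 2-[(3aS,7aR)-3a,7a-dimethyl-4,6-dioxooctahydro-1H-inden-5-yl]acetate (enolised, C5 undefined) | O=C1C(CC(=O)OC)C(=O)[C@@]2(C)CCC[C@]2(C)C1 | intermediate
14 | (3aS,7aR)-5-(2-hydroxy-2-methylpropyl)-3a,7a-dimethylhexahydro-1H-indene-4,6(2H,5H)-dione (enolised, C5 undefined) | O=C1C(CC(C)(C)O)C(=O)[C@@]2(C)CCC[C@]2(C)C1 | intermediate
15 | (3aS,7aR)-5-(2-hydroxy-2-methylpropyl)-3a,7a-dimethyl-4-oxo-2,3,3a,4,7,7a-hexahydro-1H-inden-6-yl trifluoromethanesulfonate | FC(F)(F)S(=O)(=O)OC1=C(CC(C)(C)O)C(=O)[C@@]2(C)CCC[C@]2(C)C1 | intermediate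
16 | (3aS,7aR)-5-(2-hydroxy-2-methylpropyl)-3a,7a-dimethyl-6-(2-methylprop-2-en-1-yl)-1,2,3,3a,7,7a-hexahydro-4H-inden-4-one | CC(=C)CC1=C(CC(C)(C)O)C(=O)[C@@]2(C)CCC[C@]2(C)C1 | intermediate
17 | 4-methoxy-2-methylphenol | COc1ccc(O)c(C)c1 | starting material
18 | 2-hydroxy-5-methoxy-3-methylbenzaldehyde | COc1cc(C)c(O)c(C=O)c1 | intermediate
19 | 2-(dimethoxymethyl)-4-methoxy-6-methylphenol | COc1cc(C)c(O)c(C(OC)OC)c1 | intermediate
20 | (3aS,7aR)-5-(2-hydroxy-2-methylpropyl)-6-{[(2R)-4,6-dimethoxy-2,8-dimethyl-3,4-dihydro-2H-chromen-2-yl]methyl}-3a,7a-dimethyl-1,2,3,3a,7,7a-hexahydro-4H-inden-4-one (chroman C4 epimer mixture) | COc1cc(C)c2c(c1)C(OC)C[C@@](C)(CC1=C(CC(C)(C)O)C(=O)[C@@]3(C)CCC[C@]3(C)C1)O2 | intermediate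
21 | (3aS,7aR)-5-(2-hydroxy-2-methylpropyl)-6-{[(2R)-6-methoxy-2,8-dimethyl-2H-chromen-2-yl]methyl}-3a,7a-dimethyl-1,2,3,3a,7,7a-hexahydro-4H-inden-4-one | COc1cc(C)c2c(c1)C=C[C@@](C)(CC1=C(CC(C)(C)O)C(=O)[C@@]3(C)CCC[C@]3(C)C1)O2 | target

## Step count and risks

Total step count: 15. Longest linear sequence: 13 steps (steps 1 to 11, then 14 and 15).

The three steps most likely to fail:

Step 5 (ketone Claisen rearrangement forming the second of two adjacent quaternary centres). The acid and heat may ionise or eliminate the allylic alcohol before the hindered [3,3] shift. The fallback sets out from 7 and comes back at 9. Compound 7 is heated with N,N-dimethylacetamide dimethyl acetal in xylene at 140 °C without acid. The ketene N,O-acetal methyl (1S,4S)-4-{[1-(dimethylamino)ethenyl]oxy}-1,2-dimethylcyclopent-2-ene-1-carboxylate F1 forms in the flask and rearranges with the same suprafacial sense (Eschenmoser–Claisen) to the dimethylamide methyl (1S,2S)-2-[2-(dimethylamino)-2-oxoethyl]-1,2-dimethylcyclopent-3-ene-1-carboxylate F2. MeLi (1.1 equiv, THF, −78 °C) converts the amide into the methyl ketone 9, leaving the doubly neopentylic ester, and the route continues with step 6.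

Step 10 (enol triflate of the hydroxy-dione, needed for the Stille coupling of step 11). Compound 14 may cyclodehydrate, or the free tertiary hydroxyl may displace the triflate. The fallback sets out from 14 and comes back at 16, replacing steps 10 and 11 by carbonyl-addition chemistry. TsOH (cat.) in toluene at 60 °C deliberately cyclodehydrates 14 to two separable fused 2,2-dimethyl-2,3-dihydrofuran vinylogous esters: the isomer with the ring oxygen on C4 and the ketone at C6 F3, and the isomer with the ring oxygen on C6 and the ketone at C4 F4. F3 is treated with 2-methylallylmagnesium chloride and then dilute HCl (Stork–Danheiser addition and transposition), which opens the furan ring and gives 16 directly. F4 is reduced with i-Bu2AlH and hydrolysed with dilute HCl to the transposed enone with the ketone at C6 and a C4=C5 double bond F5. 2-Methylallylmagnesium chloride adds to F5 to give the tertiary allylic alcohol F6, and pyridinium chlorochromate, [C5H5NH][CrO3Cl], in CH2Cl2 effects the oxidative 1,3-transposition to 16.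

Step 14 (the proposed new asymmetric annulation). Reactivity of the unactivated olefin, acid-induced side reactions of 16, or insufficient control at C2 may defeat it. The fallback uses known chemistry only, sets out from 16 (with 18) and comes back at 21. NaBH4 in MeOH reduces 18 to 2-(hydroxymethyl)-4-methoxy-6-methylphenol F7. Heating F7 with 16 in xylene at 170 °C (sealed tube) generates the parent ortho-quinone methide thermally, and its uncatalysed [4+2] cycloaddition with the methallyl group gives two C2-epimeric chromans. These are the (2S)-chroman F8, which has the spatial arrangement of the target (the descriptor differs only through CIP priorities), and the (2R)-chroman F9. They are diastereomers and are separated by preparative HPLC. DDQ in benzene at 80 °C then dehydrogenates F8 across C3–C4 to 21.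

Further compounds
F1 | step 5 | methyl (1S,4S)-4-{[1-(dimethylamino)ethenyl]oxy}-1,2-dimethylcyclopent-2-ene-1-carboxylate | COC(=O)[C@@]1(C)C[C@H](OC(=C)N(C)C)C=C1C
F2 | step 5 | methyl (1S,2S)-2-[2-(dimethylamino)-2-oxoethyl]-1,2-dimethylcyclopent-3-ene-1-carboxylate | COC(=O)[C@@]1(C)CC=C[C@]1(C)CC(=O)N(C)C
F3 | step 10 | tricyclic vinylogous ester, (3aS,7aR) in the numbering of 11: 2,2-dimethyl-2,3-dihydrofuran fused across C4–C5 with the ring oxygen on C4, ketone at C6 | O=C1C2=C(OC(C)(C)C2)[C@@]3(C)CCC[C@]3(C)C1
F4 | step 10 | tricyclic vinylogous ester, (3aS,7aR) in the numbering of 11: 2,2-dimethyl-2,3-dihydrofuran fused across C5–C6 with the ring oxygen on C6, ketone at C4 | C12=C(CC(C)(C)O1)C(=O)[C@@]3(C)CCC[C@]3(C)C2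
F5 | step 10 | (3aR,7aR)-5-(2-hydroxy-2-methylpropyl)-3a,7a-dimethyl-1,2,3,3a,7,7a-hexahydro-6H-inden-6-one (numbering and spatial arrangement of 11) | O=C1C(CC(C)(C)O)=C[C@@]2(C)CCC[C@]2(C)C1
F6 | step 10 | (3aR,7aR)-5-(2-hydroxy-2-methylpropyl)-3a,7a-dimethyl-6-(2-methylprop-2-en-1-yl)-2,3,3a,6,7,7a-hexahydro-1H-inden-6-ol (numbering of 11, C6 epimer mixture) | CC(=C)CC1(O)C(CC(C)(C)O)=C[C@@]2(C)CCC[C@]2(C)C1
F7 | step 14 | 2-(hydroxymethyl)-4-methoxy-6-methylphenol | COc1cc(C)c(O)c(CO)c1
F8 | step 14 | (3aS,7aR)-5-(2-hydroxy-2-methylpropyl)-6-{[(2S)-6-methoxy-2,8-dimethyl-3,4-dihydro-2H-chromen-2-yl]methyl}-3a,7a-dimethyl-1,2,3,3a,7,7a-hexahydro-4H-inden-4-one | COc1cc(C)c2c(c1)CC[C@@](C)(CC1=C(CC(C)(C)O)C(=O)[C@@]3(C)CCC[C@]3(C)C1)O2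
F9 | step 14 | (3aS,7aR)-5-(2-hydroxy-2-methylpropyl)-6-{[(2R)-6-methoxy-2,8-dimethyl-3,4-dihydro-2H-chromen-2-yl]methyl}-3a,7a-dimethyl-1,2,3,3a,7,7a-hexahydro-4H-inden-4-one | COc1cc(C)c2c(c1)CC[C@](C)(CC1=C(CC(C)(C)O)C(=O)[C@@]3(C)CCC[C@]3(C)C1)O2
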